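The ratio ρ = c_X/c_E at the latest time answers the last two questions at once: the share of X in X plus E is ρ/(1+ρ), and ρ above one puts X ahead.

| flask | L | G | remark | time |
|---|---|---|---|---|
| green | 13 mM | 24 mM | run made earlier |  |
| blue | 30 mM | 24 mM | run made earlier |  |
| amber | 20 mM | 48 mM | run made earlier |  |
| flask | 20 mM | 24.0 mM |  | 12 h |

| run | time / h | X / % | E / % |
|---|---|---|---|
| green | 1.00 | 12.6 | 35.0 |
| green | 1.50 | 18.2 | 29.8 |
| green | 2.50 | 21.5 | 22.6 |
| green | 4.00 | 25.2 | 19.2 |
| green | 8.00 | 29.8 | 17.6 |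
| green | 12.0 | 32.3 | 19.1 |
| blue | 2.00 | 18.5 | 24.5 |
| blue | 4.00 | 23.1 | 20.5 |
| blue | 6.00 | 24.5 | 17.7 |
| blue | 8.00 | 28.1 | 18.0 |
| blue | 10.0 | 31.4 | 13.9 |
| blue | 12.0 | 32.8 | 14.8 |
| amber | 1.00 | 16.9 | 34.6 |
| amber | 2.00 | 24.1 | 22.0 |
| amber | 3.00 | 27.1 | 19.8 |
| amber | 6.00 | 31.6 | 17.4 |
| amber | 12.0 | 41.1 | 15.4 |

(readings scatter by 1 percentage point)



- share of X in X plus E at 80 s
- share of X in X plus E at 25 min
- share of X in X plus E at 12 h
- which of X and E there is more of at 12 h

The green run reads as a ladder of time scales. On the fastest rung, over by the first reading at 1.00 h, X plus E reach 47.6% of the L charged. They stand at 51.4% at 12.0 h, so about half of the charge lies outside the two readings. On the middle rung, E falls from 35.0% to 19.2% by 4.00 h, and X passes it after about 2.50 h. On the slowest rung, E hovers while X gains 7.1 percentage points up to 12.0 h.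

On that rung ρ still climbs, in green from 1.31 at 4.00 h to 1.69 at 12.0 h, so it has to be read at the asked time itself and not from an earlier reading. Green and blue have the flask's G and bracket its L, and they give 1.69 and 2.22. This reckoning takes their mean, 1.95, as the lead ratio: a share of 66.1%, with X ahead. Amber, with doubled G, reads 2.67, a factor of 1.37 per doubling. It offers no early number, since 80 s and 25 min come earlier than the first reading.

The forecast gave 3%, 14% and 66%, with X ahead: “So E forms first and then gives way to X.”

The flask gave 0.879%, 12.9% and 67.3%, with X ahead at 33.5% against 16.3%, so ρ came to 2.06 against the carried 1.95.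

    L ⇌ E (K = 5.20, k = 0.0350 min⁻¹)
    L ⇌ J (K = 0.630, k = 0.0140 min⁻¹)
    G + J → X (k = 1.40 L mol⁻¹ min⁻¹)
    G + J → Z (k = 0.100 L mol⁻¹ min⁻¹)
    G + J ⇌ Q (K = 22.0 L mol⁻¹, k = 1.20 L mol⁻¹ min⁻¹)
    E ⇌ D (K = 2.60, k = 0.0190 min⁻¹)

Early in the flask, L turned into E, the kinetic product, with a forward half-life of 0.33 h, shorter than the 0.83 h into J, while E passed on into D. X drew level at 2.76 h, far earlier than 12 h, and by then G + J had been making X; at 12 h the flask held 44.2% as D.

With 96 mM of G, two doublings carry ρ to 3.66, a share of 78.5%. The computed share there is 76.5%.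

(The numbers in the tables are calculated for an exercise; the scatter is artificial.)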